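The pyran ring is cut at C4–C4a and at C2–C3. This takes out C3=C4 as an acetylene equivalent and leaves O1–C2(CH3)2 on the arene. Since O1 stands next to the C8 hydroxyl, this remainder is a hidden catechol acetonide: O1, C2 and O8 are carried as a 2,2-dimethyl-1,3-benzodioxole. In the key step SnCl4 opens that ketal towards O8. The aryl oxocarbenium ion O1=C2 then adds ethyl vinyl ether in a cationic [4+2] (oxa-Povarov) annulation that ends on C4a, the only free arene carbon. Loss of ethanol gives the chromene and the free 8-OH. The precursor, a dihydrochalcone acetonide, comes from baicalein in three steps.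

Key step: step 4

Remark: chromene numbering is used for the target and the chroman intermediate, flavone numbering for the flavones and the flavanone, and benzodioxole numbering (O1, C2, O3, C3a, C4 to C7, C7a) for the ring-opened ketones. The target has no stereocentre.

Step 1
Reactants: 1 baicalein (5,6,7-trihydroxyflavone); 2 2,2-dimethoxypropane
Product: 3 5-hydroxy-6,7-(isopropylidenedioxy)flavone (9-hydroxy-2,2-dimethyl-6-phenyl-8H-[1,3]dioxolo[4,5-g]chromen-8-one)
Conditions: 2,2-dimethoxypropane (5 equiv), p-TsOH·H2O (5 mol %), toluene/1,4-dioxane, reflux under N2, distillate passed over 4 Å MS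
Reagents that add atoms: 2,2-dimethoxypropane COC(C)(C)OC
Why: Acid-catalysed transketalisation with removal of methanol is the standard route to catechol acetonides, and under these equilibrating conditions the ketal should settle on O6/O7 because the 5-OH is held in the hydrogen bond to the C4 carbonyl.

Step 2
Reactants: 3 5-hydroxy-6,7-(isopropylidenedioxy)flavone; 4 iodomethane
Product: 5 5-methoxy-6,7-(isopropylidenedioxy)flavone (9-methoxy-2,2-dimethyl-6-phenyl-8H-[1,3]dioxolo[4,5-g]chromen-8-one)
Conditions: MeI (3 equiv), K2CO3 (3 equiv), DMF, 50 °C
Reagents that add atoms: iodomethane CI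
Why: Williamson O-methylation of the only free hydroxyl should work with excess reagent in a dipolar solvent, as chelated flavone 5-OH groups require, while the pyrone oxygen keeps the other oxygen ortho to the future ketone masked, so the two are told apart without a protecting group.

Step 3
Reactants: 5 5-methoxy-6,7-(isopropylidenedioxy)flavone
Product: 8 1-(6-hydroxy-4-methoxy-2,2-dimethyl-1,3-benzodioxol-5-yl)-3-phenylpropan-1-one (dihydrochalcone acetonide), via flavanone 6 (not isolated), via chalcone 7 (not isolated)
Conditions: H2 (4 bar), 10% Pd/C, KOH (3 equiv), EtOH/THF/H2O, rt; then 1 M HCl to pH 5, 0 °C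
Reagents that add atoms: none
Why: Catalytic hydrogenation of the chromone C2=C3 bond gives the flavanone, which in alkali opens by retro-oxa-Michael (E1cB) reaction to the chalcone phenolate that is hydrogenated in turn, the same alkaline hydrogenation that converts flavanones into dihydrochalcones; the stereocentre of 6 is racemic and vanishes on ring opening.

Step 4
Reactants: 8 1-(6-hydroxy-4-methoxy-2,2-dimethyl-1,3-benzodioxol-5-yl)-3-phenylpropan-1-one; 9 ethyl vinyl ether
Product: 11 flemistrictin D (1-(5,8-dihydroxy-7-methoxy-2,2-dimethyl-2H-chromen-6-yl)-3-phenylpropan-1-one), via 4-ethoxychroman 10 (not isolated)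
Conditions: SnCl4 (2.2 equiv), CH2Cl2, 4 Å MS, −78 °C; ethyl vinyl ether (1.2 equiv) by syringe pump over 2 h, −78 to −30 °C; then 0 °C until 10 is consumed; aq. NaHCO3
Reagents that add atoms: ethyl vinyl ether C=COCC
Why: Proposed new method: SnCl4, held in a five-membered chelate between the 4-OMe oxygen and the neighbouring ketal oxygen O3, should ionise the O3–C2 bond of 8 and so unmask the aryl oxocarbenium ion O1=C2(CH3)2(+), a cationic 2-oxadiene running over C2, O1, C7a and C7; the CH2 end of ethyl vinyl ether attacks C2 (chromene bond C2–C3) and the ethoxycarbenium ion so formed is trapped at once by C7 (chromene bond C4–C4a) to give chroman 10, whose 4-OEt group, benzylic and pushed by the 5-OH, 7-OMe and O1 donors, ionises on warming and loses H3 to leave the C3=C4 double bond and ethanol. The closest known reaction types are the SnCl4-promoted oxa-Povarov reaction of aryl acetals with alkenes, the Povarov reaction of N-aryl imines with ethyl vinyl ether and the Lewis-acid addition of vinyl ethers to acetone ketals (Müller-Cunradi–Pieroh reaction); new are the ketone-derived cation and its release from a cyclic catechol ketal, whose departing oxygen stays in the molecule as the 8-OH. The one new ring, the pyran, closes as a formal [4+2] cycloaddition whose last event is a 6-(enolendo)-exo-trig Friedel–Crafts attack of the arene on the exocyclic C=O(+)Et bond. The only new stereocentre, C4 of 10, is formed racemic and is erased by the elimination, so nothing has to be controlled. Two selectivities are needed: the sense of ketal opening, which the OMe/O3 chelate and the higher basicity of O3 (O1 is para to the ketone) should favour and which is backed by the fact that only the O1-bound cation has an unsubstituted ortho carbon to close on, and the site of arylation, which is fixed because C7 is the only C–H of the ring and lies ortho to the OH and para to the OMe. Slow addition of barely more than one equivalent of the vinyl ether at low temperature should keep its cationic oligomerisation, and its cycloaddition to the transient ortho-quinone methide, slower than the intramolecular ring closure.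

Compound list
1 | baicalein (5,6,7-trihydroxyflavone) | O=c1cc(-c2ccccc2)oc2cc(O)c(O)c(O)c12 | starting material
2 | 2,2-dimethoxypropane | COC(C)(C)OC | starting material
3 | 5-hydroxy-6,7-(isopropylidenedioxy)flavone | O=c1cc(-c2ccccc2)oc2cc3OC(C)(C)Oc3c(O)c12 | intermediate
4 | iodomethane | CI | starting material
5 | 5-methoxy-6,7-(isopropylidenedioxy)flavone | O=c1cc(-c2ccccc2)oc2cc3OC(C)(C)Oc3c(OC)c12 | intermediate
6 | 5-methoxy-6,7-(isopropylidenedioxy)flavanone (racemic, not isolated) | O=C1CC(c2ccccc2)Oc2cc3OC(C)(C)Oc3c(OC)c12 | intermediate
7 | (E)-1-(6-hydroxy-4-methoxy-2,2-dimethyl-1,3-benzodioxol-5-yl)-3-phenylprop-2-en-1-one (chalcone, not isolated) | COc1c(C(=O)/C=C/c2ccccc2)c(O)cc2OC(C)(C)Oc12 | intermediate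
8 | 1-(6-hydroxy-4-methoxy-2,2-dimethyl-1,3-benzodioxol-5-yl)-3-phenylpropan-1-one | COc1c(C(=O)CCc2ccccc2)c(O)cc2OC(C)(C)Oc12 | intermediate
9 | ethyl vinyl ether | C=COCC | starting material
10 | 1-(4-ethoxy-5,8-dihydroxy-7-methoxy-2,2-dimethylchroman-6-yl)-3-phenylpropan-1-one (racemic, not isolated) | CCOC1CC(C)(C)Oc2c(O)c(OC)c(C(=O)CCc3ccccc3)c(O)c12 | intermediate
11 | flemistrictin D | COc1c(O)c2c(c(O)c1C(=O)CCc1ccccc1)C=CC(C)(C)O2 | target

Total step count: 4. Longest linear sequence: 4 steps (from baicalein).

Steps most likely to fail

1. Step 4 (the labelled step).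
- The ketal may ionise in the opposite sense, because the O1 phenoxide is para to the ketone and is the better leaving group whenever the chelate does not operate.
- The vinyl ether may oligomerise cationically, or after protonation alkylate C7 directly.
- Excess vinyl ether may be captured by the ortho-quinone methide, and the chromene may dimerise under acid.
- The fallback uses known chemistry, sets out from 8 and returns at 11. The ketal of 8 is hydrolysed (TFA/H2O, rt) to 1-(3,4,6-trihydroxy-2-methoxyphenyl)-3-phenylpropan-1-one F1. Its hydroxyl para to the ketone, the most acidic one, is alkylated with 3-chloro-3-methylbut-1-yne (K2CO3, KI, cat. CuI, DMF) to 1-[3,6-dihydroxy-2-methoxy-4-(2-methylbut-3-yn-2-yloxy)phenyl]-3-phenylpropan-1-one F2. Heating F2 in N,N-diethylaniline triggers aromatic propargyl Claisen rearrangement to the only free ortho carbon, then a [1,5]-H shift and oxa-6π electrocyclisation to 11.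

2. Step 3.
- Saturation of the chromone double bond may be sluggish.
- Hydroxide may add at C2, followed by retro-Claisen fission.
- The benzylic ketone may be over-reduced.
- The fallback sets out from 5 and returns at 8, and it makes the fission deliberate. Refluxing 5 with aqueous-ethanolic KOH under N2 opens the pyrone to the 1,3-diketone, which is cleaved at the less hindered benzoyl carbonyl to 1-(6-hydroxy-4-methoxy-2,2-dimethyl-1,3-benzodioxol-5-yl)ethan-1-one F3. Claisen–Schmidt condensation of F3 with benzaldehyde (KOH, EtOH, rt) gives chalcone 7, now isolated. Neutral hydrogenation (H2, Pd/C, EtOAc) gives 8.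

3. Step 1.
- Transketalisation may stay incomplete because of an unfavourable equilibrium and the low solubility of baicalein.
- Some ketal may form across O5/O6.
- The pyrogallol unit may be air-oxidised at reflux.
- The fallback sets out from 1 and returns at 5. Baicalein is heated with dichlorodiphenylmethane (diphenyl ether, 170 °C), an irreversible ketalisation driven by loss of HCl, to 5-hydroxy-6,7-(diphenylmethylenedioxy)flavone F4. Methylation (MeI, K2CO3, DMF) gives 5-methoxy-6,7-(diphenylmethylenedioxy)flavone F5. Hydrolysis (AcOH/H2O, reflux) gives 6,7-dihydroxy-5-methoxyflavone F6, a more soluble catechol with only one diol pair. F6 is ketalised with 2 (cat. p-TsOH, toluene, reflux, 4 Å MS) to 5.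

Further compounds
F1 | step 4 | 1-(3,4,6-trihydroxy-2-methoxyphenyl)-3-phenylpropan-1-one | COc1c(O)c(O)cc(O)c1C(=O)CCc1ccccc1
F2 | step 4 | 1-[3,6-dihydroxy-2-methoxy-4-(2-methylbut-3-yn-2-yloxy)phenyl]-3-phenylpropan-1-one | COc1c(O)c(OC(C)(C)C#C)cc(O)c1C(=O)CCc1ccccc1
F3 | step 3 | 1-(6-hydroxy-4-methoxy-2,2-dimethyl-1,3-benzodioxol-5-yl)ethan-1-one | COc1c(C(C)=O)c(O)cc2OC(C)(C)Oc12
F4 | step 1 | 5-hydroxy-6,7-(diphenylmethylenedioxy)flavone | O=c1cc(-c2ccccc2)oc2cc3OC(c4ccccc4)(c4ccccc4)Oc3c(O)c12
F5 | step 1 | 5-methoxy-6,7-(diphenylmethylenedioxy)flavone | O=c1cc(-c2ccccc2)oc2cc3OC(c4ccccc4)(c4ccccc4)Oc3c(OC)c12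
F6 | step 1 | 6,7-dihydroxy-5-methoxyflavone | O=c1cc(-c2ccccc2)oc2cc(O)c(O)c(OC)c12
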